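## The problem

Target 19 is an isoflavan: ring A is fused to the oxygen ring C (O1, C2, C3, C4, C4a–C8a), and ring B (C1'–C6') sits on C3. C3 is the only stereocentre and must be (R), as read from the SMILES. Ring A carries five substituents: O1 on C8a, the C4 methylene on C4a, methoxy on C5, a free hydroxyl on C7 and a formyl group on C8. Three phloroglucinol oxygens therefore have to be told apart, and two carbon substituents placed on defined carbons between them. Ring B is a 2,4-dihydroxyphenyl ring with a prenyl group on C3' between the two phenols.

No second stereocentre exists to relay information to C3, so a chiral catalyst must set it. Once set it is a benzylic CH between two methylenes and is not prone to epimerisation. Three groups will not survive rough treatment: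
- the prenyl alkene, which is saturated by alkene hydrogenation catalysts and cyclises onto either neighbouring phenol under acid;
- the salicylaldehyde, which reacts with hydrides, carbenoids and allyl boronates;
- the electron-rich free phenols, which are easily oxidised.

The enabling feature is that C2 is a methylene between O1 and the aryl-bearing C3, while O1 and C4 sit on the adjacent ring carbons C8a and C4a. C2=C3 can therefore be drawn as the enol ether double bond of ring C. That ring can be closed by metathesis between an O-vinyl group on C8a and a 2-(ring B)allyl group on C4a, giving a flat isoflav-2-ene with prochiral C3.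

## Retrosynthesis

**19 back to 16 (acetal C–O bonds; oxidation level of the C8 carbon).** The three phenols are released last from tris-acetal 18. Its formyl group is traced through benzylic alcohol 17 to methyl ester 16. An aldehyde carried from the start would be methylenated in step 7 and allylborated by boronate 15 in step 12. The ester is inert to both, blocks C8 during the Claisen step, and costs only two redox steps. The forward steps need a hydride reduction of a doubly ortho-substituted benzoate, a benzylic oxidation that spares the prenyl alkene, and an acetal cleavage mild enough for a prenyl group flanked by two phenols.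

**16 to 14 and 15 (the C3'–CH2 bond).** Removing the prenyl group leaves aryl bromide 14 and prenyl boronate 15. Prenyl cannot be present earlier, because the iridium catalyst of step 11 saturates trisubstituted alkenes and the ruthenium carbene of step 10 would have a third olefin to engage. The bromine comes from 2-bromoresorcinol 4 and marks C3' without ambiguity. A late lithiation between the two acetal oxygens would compete with C6 of ring A, which is flanked in the same way. The coupling must go through the α-carbon of the allyl boronate at a bromide with two ortho substituents.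

**14 to 13 (the two C–H bonds at C2 and C3).** The stereocentre is traced to the enol ether double bond of isoflav-2-ene 13. Setting C3 in an open chain before ring closure would need an extra asymmetric C–C bond formation. Here one catalytic hydrogenation acts on a rigid substrate with a single trisubstituted alkene. The catalyst must distinguish the two faces of an enol ether whose C3 aryl group has two ortho substituents, and must leave the aryl bromide and the acetals alone.

**13 to 12 (C2=C3, the key cut).** Opening the enol ether gives diene 12, with a vinyl ether on C8a and a 1,1-disubstituted styrene on C4a. Cutting O1–C2 or C3–C4 instead would require a functionalised three-carbon chain with the stereocentre already in place. The metathesis cut needs only two alkenes and removes no functionality that is needed later. The ruthenium carbene must close the ring faster than it rests as the aryloxy carbene.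

**12 to 11 (O–vinyl bond).** The vinyl group is removed to give phenol 11. The phenol is hindered and hydrogen-bonded to the ester, so an iridium-catalysed vinyl transfer from vinyl acetate is asked to do what a simple alkylation cannot.

**11 to 10 (C4–C4a bond).** A retro-Claisen step moves the 2-arylallyl group from C4a back to the phenol oxygen, giving ether 10. Direct C-allylation of ring A would face three nucleophilic positions. In 10 the ester occupies one ortho carbon, so the [3,3] shift can end only at C4a.

**10 to 9, then 3 and 8 (C=CH2; O–CH2).** The alkene of 10 is traced to ketone 9, and 9 to phenol 3 and phenacyl bromide 8.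
- The obvious neighbour, a 2-arylallyl bromide made by allylic bromination of the α-methylstyrene, would expose the activated C5' of ring B to electrophilic bromine.
- In 8 the bromine enters through a silyl enol ether, which is far more nucleophilic than the ring.
- A Wittig reagent is avoided for 9 to 10. The basic ylide would enolise the α-aryloxy ketone, and the enolate would attack the neighbouring ester to form a 3-hydroxybenzofuran. The titanium methylidene of step 7 is not basic and prefers the ketone to the hindered ester.

**8 back to 4 (ring B).** Bromoketone 8 comes from acetophenone 6 through silyl enol ether 7. Compound 6 comes from dihydroxyacetophenone 5 by acetal protection, and 5 from 2-bromoresorcinol 4 by C-acylation. The two open activated positions of 4 are equivalent, so the acylation has one possible outcome.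

**3 back to 1 (ring A).** Phenol 3 comes from the symmetric diol 2 by mono-protection, and 2 from methyl 2,4,6-trihydroxybenzoate 1 by methylation of the 4-hydroxyl. The ester of 1 differentiates the oxygens: the para hydroxyl is the acidic, unchelated one, and the two ortho hydroxyls are equivalent until one is capped.

## Roads not taken

**Alternative 1: three-component conjunctive coupling.** The cut removes C3–C1' and C4–C4a together, leaving ring B boronic ester A2, ring A aryl bromide A3 and a two-carbon vinyl-metal unit.
- Forward step: the vinyl-metal adds to A2 to give a boron ate complex. The arylpalladium species from A3 and a chiral bisphosphine–palladium catalyst triggers migration of ring B from boron to carbon. The product is secondary boronate A1, with the (R) centre of the future C3.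
- Merits: it is the most convergent of the four plans. The stereocentre is set in a C–C bond-forming step. The prenyl group is present from the start, so no placeholder bromine and no hydrogenation are needed.
- Weak points: the palladium must insert next to two ortho oxygen substituents on an electron-rich ring, and the migrating aryl group carries an ortho silyloxy group. No ring is closed. A1 still needs a one-carbon homologation at boron, oxidation, acetal removal beside silyl ethers, ring closure, the ester-to-aldehyde change and desilylation.
- Comparison: on convergence and on carrying the prenyl group, Alternative 1 is better. The chosen plan sets against it a key step that closes ring C outright, a stereo-determining step on an isolable flat substrate, and five steps after the key step instead of about seven.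

**Alternative 2: aminocatalytic addition to a ring A quinone methide.** The cut removes C3–C4 and O1–C2, leaving sulfone A5 as the quinone methide precursor and arylacetaldehyde A6.
- Forward step: mild base releases the quinone methide from A5. The enamine of A6 with a diarylprolinol silyl ether catalyst adds at C4, and the C8a phenol closes onto the aldehyde to give lactol A4.
- Merits: ring C and the C3 stereocentre arise in one metal-free operation, with the prenyl group in place.
- Weak points: in A4, C3 is α to a masked aldehyde and can epimerise through the open hydroxy aldehyde until C2 is reduced. Removing the lactol oxygen needs either a silane with strong acid, which endangers the acetals and the prenyl group, or reduction to the diol and a separate ring closure. A6 is an electron-rich arylacetaldehyde prone to self-condensation. A5 needs free phenols on ring A, which then stay unprotected.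
- Comparison: Alternative 2 is better in forming ring and stereocentre together. The chosen plan offers a stereocentre that is never adjacent to a carbonyl group, and protected phenols throughout.

**Alternative 3: difluorobenzaldehyde as ring A, with SNAr closure of O1–C8a.** The cut removes O1–C8a, leaving open-chain alcohol A8, in which C3 already has its configuration.
- Forward step: the primary alkoxide of A8 displaces the fluoride ortho to the aldehyde with carbonate base in a dipolar aprotic solvent, giving chroman A7.
- Merits: the aldehyde is at its final oxidation level from the beginning, which saves two redox steps. The ring closure is simple, metal-free and compatible with the prenyl group.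
- Weak points: the stereocentre must be made earlier in an open chain by a separate asymmetric step. The methoxy group para to the aldehyde weakens the activation of both fluorides. A7 still carries fluorine on C7, and replacing it by hydroxyl needs a second substitution on a ring made more electron-rich by the first, beside an aldehyde that hydroxide can attack.
- Comparison: Alternative 3 is better in redox economy and reagent cost. The chosen plan takes all ring A oxygens from the phloroglucinol ester with no substitution chemistry, and sets C3 by one catalytic step on the closed ring.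

Key step: step 10

Assumption: the iridium catalyst in step 11 is used as whichever enantiomer adds hydrogen to the face that gives (3R); the sense of induction on a 3-aryl-4H-chromene is not predicted here.

## Route

Step 1
Reactants: 1 methyl 2,4,6-trihydroxybenzoate
Product: 2 methyl 2,6-dihydroxy-4-methoxybenzoate
Conditions: MeOH (1.05 equiv), PPh3, DIAD, THF, 0 °C to rt
Reagents that add atoms: methanol, CO
Why: Mitsunobu etherification; the 2- and 6-hydroxyls are hydrogen-bonded to and shielded by the ester, so the more acidic, unchelated 4-hydroxyl should take the methyl group, and the neutral conditions avoid the ring C-methylation that phloroglucinols show with MeI and base.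

Step 2
Reactants: 2 methyl 2,6-dihydroxy-4-methoxybenzoate
Product: 3 methyl 2-hydroxy-4-methoxy-6-(methoxymethoxy)benzoate
Conditions: MOMCl (1.05 equiv), iPr2NEt, CH2Cl2, 0 °C
Reagents that add atoms: chloromethyl methyl ether, COCCl
Why: Acetal protection of a phenol; the two hydroxyls of 2 are equivalent, and once one is capped the other sits in a stronger hydrogen bond to the ester and reacts much more slowly, so the reaction should stop at the mono-ether.

Step 3
Reactants: 4 2-bromoresorcinol (2-bromobenzene-1,3-diol)
Product: 5 1-(3-bromo-2,4-dihydroxyphenyl)ethan-1-one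
Conditions: AcOH, BF3·OEt2, 90 °C; aq. NaOAc
Reagents that add atoms: acetic acid, CC(=O)O
Why: Friedel–Crafts C-acylation of a resorcinol (Nencki type); the two open activated carbons are equivalent, each ortho to one hydroxyl and para to the other, and the product is deactivated as its boron chelate, so a single mono-ketone should form.

Step 4
Reactants: 5 1-(3-bromo-2,4-dihydroxyphenyl)ethan-1-one
Product: 6 1-[3-bromo-2,4-bis(methoxymethoxy)phenyl]ethan-1-one
Conditions: NaH, MOMCl, DMF, 0 °C to rt
Reagents that add atoms: chloromethyl methyl ether, COCCl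
Why: Williamson-type acetal formation; full deprotonation with NaH is chosen because the 2-hydroxyl is chelated to the ketone and flanked by bromine.

Step 5
Reactants: 6 1-[3-bromo-2,4-bis(methoxymethoxy)phenyl]ethan-1-one
Product: 8 2-bromo-1-[3-bromo-2,4-bis(methoxymethoxy)phenyl]ethan-1-one, via trimethylsilyl enol ether 7 (not isolated)
Conditions: LiN(SiMe3)2, Me3SiCl, THF, −78 °C; then NBS, −78 to 0 °C
Reagents that add atoms: N-bromosuccinimide, O=C1CCC(=O)N1Br; chlorotrimethylsilane, C[Si](C)(C)Cl (its silyl group is held in 7 only)
Why: α-Bromination of a ketone through its silyl enol ether; the enol ether is far more nucleophilic than C5' of the ring, so bromine should enter only at the methyl carbon, and no acid is formed that could cleave the acetals.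

Step 6
Reactants: 3 methyl 2-hydroxy-4-methoxy-6-(methoxymethoxy)benzoate; 8 2-bromo-1-[3-bromo-2,4-bis(methoxymethoxy)phenyl]ethan-1-one
Product: 9 methyl 2-{2-[3-bromo-2,4-bis(methoxymethoxy)phenyl]-2-oxoethoxy}-4-methoxy-6-(methoxymethoxy)benzoate
Conditions: K2CO3, acetone, rt
Reagents that add atoms: none
Why: Williamson ether synthesis with a phenacyl bromide, an electrophile reactive enough for a hydrogen-bonded phenol at room temperature; the mild base and low temperature are chosen so that the aryloxy ketone is not enolised onto the neighbouring ester.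

Step 7
Reactants: 9 methyl 2-{2-[3-bromo-2,4-bis(methoxymethoxy)phenyl]-2-oxoethoxy}-4-methoxy-6-(methoxymethoxy)benzoate
Product: 10 methyl 2-({2-[3-bromo-2,4-bis(methoxymethoxy)phenyl]prop-2-en-1-yl}oxy)-4-methoxy-6-(methoxymethoxy)benzoate
Conditions: Tebbe reagent Cp2Ti(μ-CH2)(μ-Cl)AlMe2 (1.2 equiv), pyridine, THF/toluene, −40 to 0 °C
Reagents that add atoms: Tebbe reagent, C[Al-]1(C)C[Ti]([Cl+]1)(C1C=CC=C1)C1C=CC=C1
Why: Tebbe methylenation; the titanium methylidene is not basic, so the acidic α-aryloxy ketone is not enolised, and it reacts with a ketone much faster than with a doubly ortho-substituted benzoate at low temperature.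

Step 8
Reactants: 10 methyl 2-({2-[3-bromo-2,4-bis(methoxymethoxy)phenyl]prop-2-en-1-yl}oxy)-4-methoxy-6-(methoxymethoxy)benzoate
Product: 11 methyl 3-{2-[3-bromo-2,4-bis(methoxymethoxy)phenyl]prop-2-en-1-yl}-2-hydroxy-4-methoxy-6-(methoxymethoxy)benzoate
Conditions: PhNEt2, 190 °C
Reagents that add atoms: none
Why: Aromatic Claisen rearrangement; one ortho carbon carries the ester, so the [3,3] shift and tautomerisation can end only at the future C4a, the symmetric 2-arylallyl unit returns the same 1,1-disubstituted alkene, and the basic solvent suppresses acid-catalysed addition of the new phenol to that alkene.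

Step 9
Reactants: 11 methyl 3-{2-[3-bromo-2,4-bis(methoxymethoxy)phenyl]prop-2-en-1-yl}-2-hydroxy-4-methoxy-6-(methoxymethoxy)benzoate
Product: 12 methyl 3-{2-[3-bromo-2,4-bis(methoxymethoxy)phenyl]prop-2-en-1-yl}-2-(ethenyloxy)-4-methoxy-6-(methoxymethoxy)benzoate
Conditions: vinyl acetate, [Ir(cod)Cl]2 (2 mol %), Na2CO3 (0.6 equiv), toluene, 100 °C
Reagents that add atoms: vinyl acetate, C=COC(C)=O
Why: Iridium-catalysed transfer vinylation of a phenol with vinyl acetate, the method used to make the vinyl ethers of 2-allylphenols for metathesis; the phenoxide adds to iridium-bound vinyl acetate and acetate leaves, and neither the aryl bromide nor the ester is touched.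

Step 10
Reactants: 12 methyl 3-{2-[3-bromo-2,4-bis(methoxymethoxy)phenyl]prop-2-en-1-yl}-2-(ethenyloxy)-4-methoxy-6-(methoxymethoxy)benzoate
Product: 13 methyl 3-[3-bromo-2,4-bis(methoxymethoxy)phenyl]-5-methoxy-7-(methoxymethoxy)-4H-chromene-8-carboxylate
Conditions: second-generation Grubbs catalyst [RuCl2(=CHPh)(H2IMes)(PCy3)] (10 mol %), toluene (5 mM), 80 °C, argon purge
Reagents that add atoms: none
Why: Ring-closing olefin metathesis: the ruthenium benzylidene first exchanges with the unhindered vinyl ether to give an aryloxy carbene, which undergoes [2+2] cycloaddition with the 1,1-disubstituted alkene held ortho to it, and cycloreversion of the ruthenacyclobutane releases 13 and a ruthenium methylidene that carries the chain. The closest known reaction is the closure of 2-allylaryl vinyl ethers to 4H-chromenes with the same catalyst. Ring C is closed as a six-membered cyclic enol ether from a 1,7-diene whose tether (O1, C8a, C4a, C4) contains two benzene carbons, and the new double bond C2=C3 is endocyclic. No stereocentre forms, and C3 is left trigonal and prochiral for step 11. The step needs ring closure to outrun both intermolecular metathesis and the resting of the catalyst as the heteroatom-stabilised carbene. The substrate helps in three ways: the ortho arrangement on the benzene ring fixes two tether atoms and gives a high effective molarity, an aryl oxygen stabilises the carbene less than an alkyl oxygen would, and the 1,1-disubstituted alkene does not dimerise. Dilution and removal of ethene support the closure, and the aryl bromide, acetals and ester are inert to the carbene.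

Step 11
Reactants: 13 methyl 3-[3-bromo-2,4-bis(methoxymethoxy)phenyl]-5-methoxy-7-(methoxymethoxy)-4H-chromene-8-carboxylate
Product: 14 methyl (3R)-3-[3-bromo-2,4-bis(methoxymethoxy)phenyl]-5-methoxy-7-(methoxymethoxy)-3,4-dihydro-2H-chromene-8-carboxylate
Conditions: H2 (50 bar), [Ir(cod)(tBu-PHOX)][B(C6H3-3,5-(CF3)2)4] (2 mol %, the enantiomer that delivers 3R), CH2Cl2, rt
Reagents that add atoms: none
Why: Iridium-catalysed asymmetric hydrogenation of a cyclic enol ether with a phosphinooxazoline ligand, as known for 4H-chromenes; the cationic monovalent iridium complex needs no directing group, the chiral ligand pocket selects the face of the trisubstituted C2=C3 bond and so sets C3 as (R), and aryl bromides are not reduced by this catalyst class.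

Step 12
Reactants: 14 methyl (3R)-3-[3-bromo-2,4-bis(methoxymethoxy)phenyl]-5-methoxy-7-(methoxymethoxy)-3,4-dihydro-2H-chromene-8-carboxylate; 15 4,4,5,5-tetramethyl-2-(3-methylbut-2-en-1-yl)-1,3,2-dioxaborolane (prenylboronic acid pinacol ester)
Product: 16 methyl (3R)-3-[2,4-bis(methoxymethoxy)-3-(3-methylbut-2-en-1-yl)phenyl]-5-methoxy-7-(methoxymethoxy)-3,4-dihydro-2H-chromene-8-carboxylate
Conditions: [PdCl2(IPent)(3-chloropyridine)] (3 mol %), KOH (5 M aq.), THF, 70 °C
Reagents that add atoms: none
Why: Suzuki–Miyaura coupling of an allylic boronate; the bulky N-heterocyclic carbene ligand is made for hindered bromides and favours reductive elimination from the less hindered primary allyl–palladium terminus, which should give the linear prenyl arene, and the doubly ortho-substituted methyl ester resists the aqueous base.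

Step 13
Reactants: 16 methyl (3R)-3-[2,4-bis(methoxymethoxy)-3-(3-methylbut-2-en-1-yl)phenyl]-5-methoxy-7-(methoxymethoxy)-3,4-dihydro-2H-chromene-8-carboxylate
Product: 17 {(3R)-3-[2,4-bis(methoxymethoxy)-3-(3-methylbut-2-en-1-yl)phenyl]-5-methoxy-7-(methoxymethoxy)-3,4-dihydro-2H-chromen-8-yl}methanol
Conditions: LiAlH4, THF, 0 °C to rt
Reagents that add atoms: none
Why: Hydride reduction of an ester to the primary alcohol; LiAlH4 is small enough for the hindered benzoate and leaves the isolated alkene, the acetals and the C3 centre untouched.

Step 14
Reactants: 17 {(3R)-3-[2,4-bis(methoxymethoxy)-3-(3-methylbut-2-en-1-yl)phenyl]-5-methoxy-7-(methoxymethoxy)-3,4-dihydro-2H-chromen-8-yl}methanol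
Product: 18 (3R)-3-[2,4-bis(methoxymethoxy)-3-(3-methylbut-2-en-1-yl)phenyl]-5-methoxy-7-(methoxymethoxy)-3,4-dihydro-2H-chromene-8-carbaldehyde
Conditions: MnO2 (activated, excess), CH2Cl2, rt
Reagents that add atoms: none
Why: Selective oxidation of a benzylic alcohol with manganese dioxide; the electron-rich benzylic position is oxidised readily, over-oxidation to the acid does not occur, and the prenyl alkene is not attacked.

Step 15
Reactants: 18 (3R)-3-[2,4-bis(methoxymethoxy)-3-(3-methylbut-2-en-1-yl)phenyl]-5-methoxy-7-(methoxymethoxy)-3,4-dihydro-2H-chromene-8-carbaldehyde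
Product: 19 (3R)-3-[2,4-dihydroxy-3-(3-methylbut-2-en-1-yl)phenyl]-7-hydroxy-5-methoxy-3,4-dihydro-2H-chromene-8-carbaldehyde
Conditions: HCl (3 M aq.), MeOH, 40 °C
Reagents that add atoms: none
Why: Acid-catalysed acetal exchange removes the three methoxymethyl ethers as dimethoxymethane; dilute acid in methanol at mild temperature is the usual way to free prenylated phenols, and C3, which is not adjacent to a carbonyl group, cannot epimerise.

## Compound list

1 | methyl 2,4,6-trihydroxybenzoate | COC(=O)c1c(O)cc(O)cc1O | starting material
2 | methyl 2,6-dihydroxy-4-methoxybenzoate | COC(=O)c1c(O)cc(OC)cc1O | intermediate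
3 | methyl 2-hydroxy-4-methoxy-6-(methoxymethoxy)benzoate | COC(=O)c1c(O)cc(OC)cc1OCOC | intermediate
4 | 2-bromoresorcinol (2-bromobenzene-1,3-diol) | Oc1cccc(O)c1Br | starting material
5 | 1-(3-bromo-2,4-dihydroxyphenyl)ethan-1-one | CC(=O)c1ccc(O)c(Br)c1O | intermediate
6 | 1-[3-bromo-2,4-bis(methoxymethoxy)phenyl]ethan-1-one | CC(=O)c1ccc(OCOC)c(Br)c1OCOC | intermediate
7 | {[1-(3-bromo-2,4-bis(methoxymethoxy)phenyl)ethenyl]oxy}trimethylsilane (not isolated) | C=C(O[Si](C)(C)C)c1ccc(OCOC)c(Br)c1OCOC | intermediate
8 | 2-bromo-1-[3-bromo-2,4-bis(methoxymethoxy)phenyl]ethan-1-one | O=C(CBr)c1ccc(OCOC)c(Br)c1OCOC | intermediate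
9 | methyl 2-{2-[3-bromo-2,4-bis(methoxymethoxy)phenyl]-2-oxoethoxy}-4-methoxy-6-(methoxymethoxy)benzoate | COC(=O)c1c(OCOC)cc(OC)cc1OCC(=O)c1ccc(OCOC)c(Br)c1OCOC | intermediate
10 | methyl 2-({2-[3-bromo-2,4-bis(methoxymethoxy)phenyl]prop-2-en-1-yl}oxy)-4-methoxy-6-(methoxymethoxy)benzoate | COC(=O)c1c(OCOC)cc(OC)cc1OCC(=C)c1ccc(OCOC)c(Br)c1OCOC | intermediate
11 | methyl 3-{2-[3-bromo-2,4-bis(methoxymethoxy)phenyl]prop-2-en-1-yl}-2-hydroxy-4-methoxy-6-(methoxymethoxy)benzoate | COC(=O)c1c(OCOC)cc(OC)c(CC(=C)c2ccc(OCOC)c(Br)c2OCOC)c1O | intermediate
12 | methyl 3-{2-[3-bromo-2,4-bis(methoxymethoxy)phenyl]prop-2-en-1-yl}-2-(ethenyloxy)-4-methoxy-6-(methoxymethoxy)benzoate | COC(=O)c1c(OCOC)cc(OC)c(CC(=C)c2ccc(OCOC)c(Br)c2OCOC)c1OC=C | intermediate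
13 | methyl 3-[3-bromo-2,4-bis(methoxymethoxy)phenyl]-5-methoxy-7-(methoxymethoxy)-4H-chromene-8-carboxylate | COc1cc(OCOC)c(C(=O)OC)c2c1CC(c1ccc(OCOC)c(Br)c1OCOC)=CO2 | intermediate
14 | methyl (3R)-3-[3-bromo-2,4-bis(methoxymethoxy)phenyl]-5-methoxy-7-(methoxymethoxy)-3,4-dihydro-2H-chromene-8-carboxylate | COc1cc(OCOC)c(C(=O)OC)c2c1C[C@H](c1ccc(OCOC)c(Br)c1OCOC)CO2 | intermediate
15 | 4,4,5,5-tetramethyl-2-(3-methylbut-2-en-1-yl)-1,3,2-dioxaborolane (prenylboronic acid pinacol ester) | CC(C)=CCB1OC(C)(C)C(C)(C)O1 | starting material
16 | methyl (3R)-3-[2,4-bis(methoxymethoxy)-3-(3-methylbut-2-en-1-yl)phenyl]-5-methoxy-7-(methoxymethoxy)-3,4-dihydro-2H-chromene-8-carboxylate | COc1cc(OCOC)c(C(=O)OC)c2c1C[C@H](c1ccc(OCOC)c(CC=C(C)C)c1OCOC)CO2 | intermediate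
17 | {(3R)-3-[2,4-bis(methoxymethoxy)-3-(3-methylbut-2-en-1-yl)phenyl]-5-methoxy-7-(methoxymethoxy)-3,4-dihydro-2H-chromen-8-yl}methanol | COc1cc(OCOC)c(CO)c2c1C[C@H](c1ccc(OCOC)c(CC=C(C)C)c1OCOC)CO2 | intermediate
18 | (3R)-3-[2,4-bis(methoxymethoxy)-3-(3-methylbut-2-en-1-yl)phenyl]-5-methoxy-7-(methoxymethoxy)-3,4-dihydro-2H-chromene-8-carbaldehyde | COc1cc(OCOC)c(C=O)c2c1C[C@H](c1ccc(OCOC)c(CC=C(C)C)c1OCOC)CO2 | intermediate
19 | (3R)-3-[2,4-dihydroxy-3-(3-methylbut-2-en-1-yl)phenyl]-7-hydroxy-5-methoxy-3,4-dihydro-2H-chromene-8-carbaldehyde | COc1cc(O)c(C=O)c2c1C[C@H](c1ccc(O)c(CC=C(C)C)c1O)CO2 | target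

## Step count and least certain steps

Total: 15 steps. Longest linear sequence: 13 steps (steps 3 to 15, from 4); the ring A branch (steps 1 and 2) joins at step 6.

**Step 10 (key step).** The most likely failure is arrest of the catalyst as the aryloxy carbene, possibly chelated by the neighbouring ester carbonyl, before it engages the hindered 1,1-disubstituted alkene with its ortho-substituted aryl group. Migration of either double bond by ruthenium hydrides formed on prolonged heating is the second concern. The fallback closes ring C by acetal chemistry and sets out from phenol 11. Hydroboration with 9-BBN and oxidation with NaBO3 should give racemic methyl 3-{2-[3-bromo-2,4-bis(methoxymethoxy)phenyl]-3-hydroxypropyl}-2-hydroxy-4-methoxy-6-(methoxymethoxy)benzoate F1. Oxidation of its primary alcohol with SO3·pyridine in DMSO gives an aldehyde that closes onto the phenol as methyl 3-[3-bromo-2,4-bis(methoxymethoxy)phenyl]-2-hydroxy-5-methoxy-7-(methoxymethoxy)-3,4-dihydro-2H-chromene-8-carboxylate F2, a lactol. Mesylation with MsCl and Et3N with elimination then gives the enol ether, and the route is rejoined at 13.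

**Step 9.** The phenol lies between the ester and the benzylic methylene and is hydrogen-bonded, so vinyl transfer may stall. The iridium catalyst at 100 °C may also move the 1,1-disubstituted alkene into conjugation. The fallback builds the vinyl group in two stages from 11.
- Alkylation with excess 1,2-dibromoethane and K2CO3 should give methyl 2-(2-bromoethoxy)-3-{2-[3-bromo-2,4-bis(methoxymethoxy)phenyl]prop-2-en-1-yl}-4-methoxy-6-(methoxymethoxy)benzoate F3.
- Sodium benzeneselenolate (from PhSeSePh and NaBH4) converts it into methyl 3-{2-[3-bromo-2,4-bis(methoxymethoxy)phenyl]prop-2-en-1-yl}-4-methoxy-6-(methoxymethoxy)-2-[2-(phenylselanyl)ethoxy]benzoate F4.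
- Oxidation with NaIO4 gives methyl 2-[2-(benzeneseleninyl)ethoxy]-3-{2-[3-bromo-2,4-bis(methoxymethoxy)phenyl]prop-2-en-1-yl}-4-methoxy-6-(methoxymethoxy)benzoate F5, the selenoxide. Its syn-elimination on warming returns to the route at 12 without strong base.

**Step 11.** Face selection may be poor or conversion slow, because the aryl group on C3 has two ortho substituents and the substrate has no coordinating group. The acidic iridium hydrides may also shift the enol ether double bond or loosen an acetal. The fallback sets C3 by asymmetric hydroboration and sets out from 11.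
- Copper-catalysed enantioselective hydroboration of the 1,1-disubstituted alkene (CuCl, NaOtBu, one antipode of DTBM-SEGPHOS, excess HBpin, which also masks the phenol as its borate) should give methyl 3-{(2R)-2-[3-bromo-2,4-bis(methoxymethoxy)phenyl]-3-(4,4,5,5-tetramethyl-1,3,2-dioxaborolan-2-yl)propyl}-2-hydroxy-4-methoxy-6-(methoxymethoxy)benzoate F6.
- Oxidation with NaBO3 gives methyl 3-{(2R)-2-[3-bromo-2,4-bis(methoxymethoxy)phenyl]-3-hydroxypropyl}-2-hydroxy-4-methoxy-6-(methoxymethoxy)benzoate F7.
- Mitsunobu closure of the phenol onto the primary alcohol (PPh3, DIAD) does not touch the stereocentre and returns to the route at 14.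

**Step 12.** Coupling through the γ-carbon of the allyl boronate would give the 1,1-dimethylallyl isomer. Protodeboronation of 15 may also outrun oxidative addition at the bromide between two acetal oxygens. The fallback separates carbon–carbon coupling from the alkene substitution pattern and sets out from 14. Coupling with allylboronic acid pinacol ester under the same palladium catalyst, where both allyl termini are identical, should give methyl (3R)-3-[2,4-bis(methoxymethoxy)-3-(prop-2-en-1-yl)phenyl]-5-methoxy-7-(methoxymethoxy)-3,4-dihydro-2H-chromene-8-carboxylate F8. Cross-metathesis with 2-methylbut-2-ene and the second-generation Grubbs catalyst returns to the route at 16.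

**Step 15.** Acid may add a flanking phenol across the prenyl alkene to form a 2,2-dimethylchroman ring before the last acetal is gone. The fallback keeps the tertiary-cation-forming alkene out of the acid step and sets out from 14 through F8, described under step 12.
- Reduction with LiAlH4 gives {(3R)-3-[2,4-bis(methoxymethoxy)-3-(prop-2-en-1-yl)phenyl]-5-methoxy-7-(methoxymethoxy)-3,4-dihydro-2H-chromen-8-yl}methanol F9.
- Oxidation with MnO2 gives (3R)-3-[2,4-bis(methoxymethoxy)-3-(prop-2-en-1-yl)phenyl]-5-methoxy-7-(methoxymethoxy)-3,4-dihydro-2H-chromene-8-carbaldehyde F10.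
- Treatment with HCl in MeOH frees (3R)-3-[2,4-dihydroxy-3-(prop-2-en-1-yl)phenyl]-7-hydroxy-5-methoxy-3,4-dihydro-2H-chromene-8-carbaldehyde F11. Its terminal allyl group would cyclise only through a secondary cation.
- Cross-metathesis of F11 with 2-methylbut-2-ene (second-generation Grubbs catalyst), which tolerates phenols and aldehydes, completes the prenyl group and arrives at 19.

## Further compounds

F1 | step 10 | methyl 3-{2-[3-bromo-2,4-bis(methoxymethoxy)phenyl]-3-hydroxypropyl}-2-hydroxy-4-methoxy-6-(methoxymethoxy)benzoate (racemic) | COC(=O)c1c(OCOC)cc(OC)c(CC(CO)c2ccc(OCOC)c(Br)c2OCOC)c1O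
F2 | step 10 | methyl 3-[3-bromo-2,4-bis(methoxymethoxy)phenyl]-2-hydroxy-5-methoxy-7-(methoxymethoxy)-3,4-dihydro-2H-chromene-8-carboxylate (lactol, mixture of stereoisomers) | COc1cc(OCOC)c(C(=O)OC)c2c1CC(c1ccc(OCOC)c(Br)c1OCOC)C(O)O2
F3 | step 9 | methyl 2-(2-bromoethoxy)-3-{2-[3-bromo-2,4-bis(methoxymethoxy)phenyl]prop-2-en-1-yl}-4-methoxy-6-(methoxymethoxy)benzoate | COC(=O)c1c(OCOC)cc(OC)c(CC(=C)c2ccc(OCOC)c(Br)c2OCOC)c1OCCBr
F4 | step 9 | methyl 3-{2-[3-bromo-2,4-bis(methoxymethoxy)phenyl]prop-2-en-1-yl}-4-methoxy-6-(methoxymethoxy)-2-[2-(phenylselanyl)ethoxy]benzoate | COC(=O)c1c(OCOC)cc(OC)c(CC(=C)c2ccc(OCOC)c(Br)c2OCOC)c1OCC[Se]c1ccccc1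
F5 | step 9 | methyl 2-[2-(benzeneseleninyl)ethoxy]-3-{2-[3-bromo-2,4-bis(methoxymethoxy)phenyl]prop-2-en-1-yl}-4-methoxy-6-(methoxymethoxy)benzoate | COC(=O)c1c(OCOC)cc(OC)c(CC(=C)c2ccc(OCOC)c(Br)c2OCOC)c1OCC[Se](=O)c1ccccc1
F6 | step 11 | methyl 3-{(2R)-2-[3-bromo-2,4-bis(methoxymethoxy)phenyl]-3-(4,4,5,5-tetramethyl-1,3,2-dioxaborolan-2-yl)propyl}-2-hydroxy-4-methoxy-6-(methoxymethoxy)benzoate | COC(=O)c1c(OCOC)cc(OC)c(C[C@H](c2ccc(OCOC)c(Br)c2OCOC)CB2OC(C)(C)C(C)(C)O2)c1O
F7 | step 11 | methyl 3-{(2R)-2-[3-bromo-2,4-bis(methoxymethoxy)phenyl]-3-hydroxypropyl}-2-hydroxy-4-methoxy-6-(methoxymethoxy)benzoate | COC(=O)c1c(OCOC)cc(OC)c(C[C@H](c2ccc(OCOC)c(Br)c2OCOC)CO)c1O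
F8 | step 12 | methyl (3R)-3-[2,4-bis(methoxymethoxy)-3-(prop-2-en-1-yl)phenyl]-5-methoxy-7-(methoxymethoxy)-3,4-dihydro-2H-chromene-8-carboxylate | COc1cc(OCOC)c(C(=O)OC)c2c1C[C@H](c1ccc(OCOC)c(CC=C)c1OCOC)CO2
F9 | step 15 | {(3R)-3-[2,4-bis(methoxymethoxy)-3-(prop-2-en-1-yl)phenyl]-5-methoxy-7-(methoxymethoxy)-3,4-dihydro-2H-chromen-8-yl}methanol | COc1cc(OCOC)c(CO)c2c1C[C@H](c1ccc(OCOC)c(CC=C)c1OCOC)CO2
F10 | step 15 | (3R)-3-[2,4-bis(methoxymethoxy)-3-(prop-2-en-1-yl)phenyl]-5-methoxy-7-(methoxymethoxy)-3,4-dihydro-2H-chromene-8-carbaldehyde | COc1cc(OCOC)c(C=O)c2c1C[C@H](c1ccc(OCOC)c(CC=C)c1OCOC)CO2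
F11 | step 15 | (3R)-3-[2,4-dihydroxy-3-(prop-2-en-1-yl)phenyl]-7-hydroxy-5-methoxy-3,4-dihydro-2H-chromene-8-carbaldehyde | COc1cc(O)c(C=O)c2c1C[C@H](c1ccc(O)c(CC=C)c1O)CO2
A1 | alternative 1 | methyl 3-{(2R)-2-[2,4-bis(tert-butyldimethylsilyloxy)-3-(3-methylbut-2-en-1-yl)phenyl]-2-(4,4,5,5-tetramethyl-1,3,2-dioxaborolan-2-yl)ethyl}-4-methoxy-2,6-bis(methoxymethoxy)benzoate | COC(=O)c1c(OCOC)cc(OC)c(C[C@@H](B2OC(C)(C)C(C)(C)O2)c2ccc(O[Si](C)(C)C(C)(C)C)c(CC=C(C)C)c2O[Si](C)(C)C(C)(C)C)c1OCOC
A2 | alternative 1 | 2-[2,4-bis(tert-butyldimethylsilyloxy)-3-(3-methylbut-2-en-1-yl)phenyl]-4,4,5,5-tetramethyl-1,3,2-dioxaborolane | CC(C)=CCc1c(O[Si](C)(C)C(C)(C)C)ccc(B2OC(C)(C)C(C)(C)O2)c1O[Si](C)(C)C(C)(C)C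
A3 | alternative 1 | methyl 3-bromo-4-methoxy-2,6-bis(methoxymethoxy)benzoate | COC(=O)c1c(OCOC)cc(OC)c(Br)c1OCOC
A4 | alternative 2 | methyl (3R)-3-[2,4-bis(methoxymethoxy)-3-(3-methylbut-2-en-1-yl)phenyl]-2,7-dihydroxy-5-methoxy-3,4-dihydro-2H-chromene-8-carboxylate (both C2 epimers) | COc1cc(O)c(C(=O)OC)c2c1C[C@H](c1ccc(OCOC)c(CC=C(C)C)c1OCOC)C(O)O2
A5 | alternative 2 | methyl 3-[(benzenesulfonyl)methyl]-2,6-dihydroxy-4-methoxybenzoate | COC(=O)c1c(O)cc(OC)c(CS(=O)(=O)c2ccccc2)c1O
A6 | alternative 2 | 2-[2,4-bis(methoxymethoxy)-3-(3-methylbut-2-en-1-yl)phenyl]acetaldehyde | O=CCc1ccc(OCOC)c(CC=C(C)C)c1OCOC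
A7 | alternative 3 | (3R)-3-[2,4-bis(methoxymethoxy)-3-(3-methylbut-2-en-1-yl)phenyl]-7-fluoro-5-methoxy-3,4-dihydro-2H-chromene-8-carbaldehyde | COc1cc(F)c(C=O)c2c1C[C@H](c1ccc(OCOC)c(CC=C(C)C)c1OCOC)CO2
A8 | alternative 3 | 3-{(2R)-2-[2,4-bis(methoxymethoxy)-3-(3-methylbut-2-en-1-yl)phenyl]-3-hydroxypropyl}-2,6-difluoro-4-methoxybenzaldehyde | COc1cc(F)c(C=O)c(F)c1C[C@H](c1ccc(OCOC)c(CC=C(C)C)c1OCOC)CO
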